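**Strategy.** Everything rests on cutting the C2–C3 bond of the ten-membered ring and parking acyl carbon C3 on the C8 oxygen. The precursor is therefore a seven-membered Z-enoate lactone (O8, C3–C8) fused to the α-methylene-γ-lactone, with a 2-silyloxy-2-methyl-3-oxobutyl chain on C8. This works because C10 is quaternary, so the C1 ketone enolises only at C2, and because the Z C4=C5–C6–C7 segment lets C3 reach O8. One enolate O-to-C acyl transfer makes C2–C3, breaks C3–O8, delivers the C1–C10 carbocycle as a 1,3-diketone and frees the C8 hydroxyl for the angelate; acid then closes the C3–O–C10 furanone.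

Key step: step 14

Remark: germacrane atom labels are used for all intermediates (C1 ketone, C2, C3, C4 with methyl C15, C5, C6 lactone carbinol, C7, C8 ester carbinol, C9, C10 quaternary carbinol with methyl C14, C11–C13 methylene lactone); CIP descriptors are those of each compound itself and change where only priorities change.

**Route**

Step 1
Reactants: 1 (S)-lactic acid
Product: 2 (2S,5S)-2-tert-butyl-5-methyl-1,3-dioxolan-4-one (cis)
Conditions: t-BuCHO, cat. TsOH·H2O, cat. H2SO4, pentane, reflux, Dean–Stark; crystallisation from pentane/Et2O, −78 °C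
Reagents that add atoms: pivalaldehyde CC(C)(C)C=O
Why: Acid-catalysed acetalisation with removal of water should favour the cis-2,5-disubstituted dioxolanone, which stores the lactic acid configuration in the new acetal centre C2 (Seebach self-regeneration of stereocentres) and is purified by low-temperature crystallisation.

Step 2
Reactants: 2 (2S,5S)-2-tert-butyl-5-methyl-1,3-dioxolan-4-one; 3 allyl bromide
Product: 5 (2S,5R)-2-tert-butyl-5-methyl-5-(prop-2-en-1-yl)-1,3-dioxolan-4-one, via dioxolanone lithium enolate 4 (not isolated)
Conditions: LDA, THF, −78 °C; then allyl bromide, −78 → −30 °C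
Reagents that add atoms: none
Why: The planar enolate is alkylated (SN2 on the allylic bromide) on the face opposite the tert-butyl group, so allyl takes the place of the former hydrogen and the quaternary centre (future C10) forms with overall retention.

Step 3
Reactants: 5 (2S,5R)-2-tert-butyl-5-methyl-5-(prop-2-en-1-yl)-1,3-dioxolan-4-one
Product: 7 (R)-3-hydroxy-3-methylhex-5-en-2-one, via lithium lactolate 6 (not isolated)
Conditions: MeLi (1.05 equiv), THF, −78 °C; AcOH, −78 °C, then aqueous work-up; the volatile product is carried on as a concentrated solution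
Reagents that add atoms: methyllithium [Li]C
Why: Organolithium monoaddition to the dioxolanone carbonyl is expected to stop at the lactolate, which is stable at −78 °C and collapses only on protonation with loss of pivalaldehyde to the α-hydroxy methyl ketone (the new methyl is C2), leaving the quaternary stereocentre untouched.

Step 4
Reactants: 7 (R)-3-hydroxy-3-methylhex-5-en-2-one
Product: 8 (R)-3-(tert-butyldimethylsilyloxy)-3-methylhex-5-en-2-one
Conditions: TBSOTf, 2,6-lutidine, CH2Cl2, 0 °C
Reagents that add atoms: tert-butyldimethylsilyl triflate CC(C)(C)[Si](C)(C)OS(=O)(=O)C(F)(F)F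
Why: Silyl triflate with a hindered pyridine base silylates tertiary alcohols reliably, and the TBS ether masks O10 through the base-mediated key step until acid releases it for furanone closure.

Step 5
Reactants: 8 (R)-3-(tert-butyldimethylsilyloxy)-3-methylhex-5-en-2-one
Product: 9 (R)-3-(tert-butyldimethylsilyloxy)-3-methyl-4-oxopentanal
Conditions: O3, CH2Cl2, −78 °C; then PPh3, −78 °C → rt
Reagents that add atoms: ozone [O-][O+]=O
Why: Ozonolysis with reductive work-up cleaves the terminal alkene to the C8 aldehyde, while the ketone and silyl ether are inert to ozone.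

Step 6
Reactants: 10 (S)-but-3-ene-1,2-diol
Product: 11 (S)-1-(triethylsilyloxy)but-3-en-2-ol
Conditions: TESCl (1.0 equiv), imidazole, CH2Cl2, −40 °C
Reagents that add atoms: chlorotriethylsilane CC[Si](Cl)(CC)CC
Why: At low temperature the primary hydroxyl is silylated faster than the secondary allylic one for steric reasons, leaving the future C6 carbinol free; its configuration is bought.

Step 7
Reactants: 11 (S)-1-(triethylsilyloxy)but-3-en-2-ol; 12 2-(bromomethyl)acrylic acid
Product: 13 (S)-1-(triethylsilyloxy)but-3-en-2-yl 2-(bromomethyl)acrylate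
Conditions: DCC, DMAP (5 mol %), CH2Cl2, 0 °C
Reagents that add atoms: none
Why: Steglich esterification acylates the secondary alcohol with retention (its C–O bond is not broken), and low temperature with little DMAP limits SN2' attack on the allylic bromide.

Step 8
Reactants: 13 (S)-1-(triethylsilyloxy)but-3-en-2-yl 2-(bromomethyl)acrylate
Product: 14 (S)-3-(bromomethyl)-5-(triethylsilyloxymethyl)furan-2(5H)-one
Conditions: Grubbs II (5 mol %), CH2Cl2, 40 °C, 0.02 M
Reagents that add atoms: none
Why: Ring-closing metathesis of the vinyl group with the 2-substituted acrylate closes the five-membered butenolide with loss of ethylene, and the allylic bromide is tolerated by the ruthenium carbene.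

Step 9
Reactants: 9 (R)-3-(tert-butyldimethylsilyloxy)-3-methyl-4-oxopentanal; 14 (S)-3-(bromomethyl)-5-(triethylsilyloxymethyl)furan-2(5H)-one
Product: 16 α-methylene-γ-lactone carbinol (6S,7R,8S,10R; 8-epi), via allylzinc bromide 15 (not isolated)
Conditions: Zn dust, THF/sat. aq. NH4Cl, 0 °C → rt
Reagents that add atoms: none
Why: In this Barbier allylation the allylzinc adds to the aldehyde through its γ-carbon C7 in a closed chair transition state, which regenerates the exocyclic C11=C13 alkene; C7 is set by attack anti to the CH2OTES group on C6 (6,7-trans), C8 by the chair of the ring-locked E-type allylmetal (7,8-anti, 8S), and the hindered α-silyloxy ketone is not attacked.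

Step 10
Reactants: 16 α-methylene-γ-lactone carbinol (6S,7R,8S,10R); 17 methacrylic acid
Product: 18 C8 methacrylate (6S,7R,8R,10R)
Conditions: PPh3, DIAD, toluene, 0 °C → rt
Reagents that add atoms: none
Why: Mitsunobu esterification displaces the activated C8 oxygen by methacrylate in an SN2 step, so C8 is inverted to the natural configuration while the ester needed for the second metathesis is installed.

Step 11
Reactants: 18 C8 methacrylate (6S,7R,8R,10R)
Product: 20 C5 aldehyde (6S,7R,8R,10R), via alkoxydimethylsulfonium chloride 19 (not isolated)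
Conditions: (COCl)2, DMSO, CH2Cl2, −78 → −40 °C; then Et3N, −78 → 0 °C
Reagents that add atoms: none
Why: Direct Swern oxidation of a primary triethylsilyl ether (silyl–sulfonium exchange, then ylide fragmentation) gives the aldehyde in one operation, the tertiary TBS ether, ketone and both acrylate units being inert and the cold amine stage protecting the C6 centre α to the new aldehyde.

Step 12
Reactants: 20 C5 aldehyde (6S,7R,8R,10R)
Product: 21 C5 vinyl compound (6R,7R,8R,10R)
Conditions: CH2I2, Zn, Ti(OiPr)4 (mediator), THF, rt
Reagents that add atoms: diiodomethane ICI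
Why: The non-basic gem-dimetallic reagent of the Takai methylenation reacts with aldehydes much faster than with ketones, esters or lactones, so only C5 becomes the vinyl group and the α-acyloxy centre C6 is not epimerised.

Step 13
Reactants: 21 C5 vinyl compound (6R,7R,8R,10R)
Product: 22 trans-fused bis-lactone (6R,7R,8R,10R): seven-membered Z-enoate lactone O8–C3(=O)–C4(Me)=C5–C6–C7–C8 on the α-methylene-γ-lactone; C8 carries the (R)-2-(tert-butyldimethylsilyloxy)-2-methyl-3-oxobutyl chain
Conditions: Grubbs II (10 mol %), toluene, 80 °C, 0.003 M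
Reagents that add atoms: none
Why: Ring-closing metathesis of the C5 vinyl group with the methacrylate closes the seven-membered lactone with loss of ethylene; the ring size admits only the Z C4=C5 alkene, the trans-lactone holds both partners close, and closure of C5 onto the α-methylene group would need a bridgehead alkene.

Step 14
Reactants: 22 trans-fused bis-lactone (6R,7R,8R,10R)
Product: 26 ten-membered 1,3-diketone (6R,7R,8R,10R; free 8-OH; 10-OTBS), via methyl ketone lithium enolate 23 (not isolated), via oxygen-bridged tetrahedral alkoxide 24 (not isolated), via dilithium diketonate alkoxide 25 (not isolated)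
Conditions: 22 added slowly to LiHMDS (2.2 equiv), THF, −78 °C, 0.002 M; −78 → −40 °C; AcOH, −78 °C; crude product used at once
Reagents that add atoms: none
Why: Proposed new method: LiHMDS can deprotonate the C1 ketone only at C2 because C10 is fully substituted, and the resulting enolate 23 adds to lactone carbonyl C3 in a 7-exo-trig closure to give the O8-bridged bicyclo[4.4.1] alkoxide 24, which collapses by breaking C3–O8 so that the two seven-membered rings merge into the ten-membered carbocycle C1–C10. The closest known reaction types are the Baker–Venkataraman O-to-C acyl shift, Claisen and Dieckmann acylation of ketone enolates by esters and lactones, and ring enlargements in which a side chain inserts into a cyclic acyl donor; a seven-to-ten enlargement of an enoate lactone of this kind has no direct precedent. The ten-membered ring is thus closed at C2–C3 through a seven-membered transition state followed by fragmentation, not by end-to-end macrocyclisation, and no stereocentre is created (C3 is stereogenic only in 24, where the one-atom oxygen bridge fixes it; C6, C7, C8 and C10 are spectators). The step needs attack at C3 and not at the γ-lactone carbonyl C12 or the Michael positions C13 and C5, which the substrate secures by ring size (seven- against eight-membered closures) and by the s-cis ester geometry forced on the seven-membered lactone, which makes C3 the best acyl donor. It also needs C- over O-acylation and no return, which is expected because only the C-acylated product is drained from the equilibria as the lithium 1,3-diketonate 25 by the second equivalent of base, while slow addition to cold excess base at high dilution disfavours intermolecular aldol and Claisen reactions. Acetic acid is added at −78 °C so that diketonate and C8 alkoxide are protonated together before the alkoxide can translactonise onto C12.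

Step 15
Reactants: 26 ten-membered 1,3-diketone (6R,7R,8R,10R)
Product: 29 8-hydroxy furanoheliangolide (6R,7R,8R,10R), via desilylated hydroxy diketone 27 (not isolated), via cyclic hemiketal 28 (not isolated)
Conditions: 48% aq. HF, MeCN, 0 °C → rt
Reagents that add atoms: none
Why: HF cleaves the tertiary silyl ether, the freed C10 hydroxyl adds to C3 (5-exo-trig) and the hemiketal loses water to the conjugated 3(2H)-furanone (known cyclodehydration of α'-hydroxy-1,3-diketones), a sink that removes the 1,3-diketone and with it the retro-Claisen option, while C10 keeps its configuration because its C–O bond is not broken.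

Step 16
Reactants: 29 8-hydroxy furanoheliangolide; 30 angelic acid
Product: 32 15-deoxybudlein A, via angeloyl trichlorobenzoyl mixed anhydride 31 (not isolated)
Conditions: 30, 2,4,6-Cl3C6H2COCl, Et3N, toluene, rt; then 29, 80 °C (no DMAP)
Reagents that add atoms: none
Why: In this Yamaguchi-type esterification the mixed anhydride is attacked by the C8 hydroxyl at the less hindered angeloyl carbonyl, and without a nucleophilic catalyst the Z geometry of the angelate should be kept; C8 is retained because its C–O bond is not broken.

**Compound list**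

1 | (S)-lactic acid | C[C@H](O)C(=O)O | starting material
2 | (2S,5S)-2-tert-butyl-5-methyl-1,3-dioxolan-4-one (cis) | C[C@@H]1O[C@H](C(C)(C)C)OC1=O | intermediate
3 | allyl bromide | C=CCBr | starting material
4 | lithium enolate of 2 (not isolated) | CC1=C(O[Li])O[C@@H](C(C)(C)C)O1 | intermediate
5 | (2S,5R)-2-tert-butyl-5-methyl-5-(prop-2-en-1-yl)-1,3-dioxolan-4-one | C=CC[C@@]1(C)O[C@H](C(C)(C)C)OC1=O | intermediate
6 | lithium lactolate from methyl addition to C4 of 5 (not isolated; lactol carbon unassigned) | C=CC[C@@]1(C)O[C@H](C(C)(C)C)OC1(C)O[Li] | intermediate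
7 | (R)-3-hydroxy-3-methylhex-5-en-2-one | C=CC[C@@](C)(O)C(C)=O | intermediate
8 | (R)-3-(tert-butyldimethylsilyloxy)-3-methylhex-5-en-2-one | C=CC[C@@](C)(O[Si](C)(C)C(C)(C)C)C(C)=O | intermediate
9 | (R)-3-(tert-butyldimethylsilyloxy)-3-methyl-4-oxopentanal (C8–C9–C10–C1–C2 fragment) | CC(=O)[C@@](C)(CC=O)O[Si](C)(C)C(C)(C)C | intermediate
10 | (S)-but-3-ene-1,2-diol | C=C[C@@H](CO)O | starting material
11 | (S)-1-(triethylsilyloxy)but-3-en-2-ol | C=C[C@H](O)CO[Si](CC)(CC)CC | intermediate
12 | 2-(bromomethyl)acrylic acid | C=C(CBr)C(=O)O | starting material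
13 | (S)-1-(triethylsilyloxy)but-3-en-2-yl 2-(bromomethyl)acrylate | C=C(CBr)C(=O)O[C@@H](C=C)CO[Si](CC)(CC)CC | intermediate
14 | (S)-3-(bromomethyl)-5-(triethylsilyloxymethyl)furan-2(5H)-one | BrCC1=C[C@@H](CO[Si](CC)(CC)CC)OC1=O | intermediate
15 | allylzinc bromide from 14 (not isolated) | Br[Zn]CC1=C[C@@H](CO[Si](CC)(CC)CC)OC1=O | intermediate
16 | (4R,5S)-4-[(1S,3R)-3-(tert-butyldimethylsilyloxy)-1-hydroxy-3-methyl-4-oxopentyl]-3-methylidene-5-(triethylsilyloxymethyl)oxolan-2-one (6S,7R,8S,10R; 8-epi carbinol) | C=C1C(=O)O[C@H](CO[Si](CC)(CC)CC)[C@H]1[C@@H](O)C[C@@](C)(O[Si](C)(C)C(C)(C)C)C(C)=O | intermediate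
17 | methacrylic acid | C=C(C)C(=O)O | starting material
18 | (1R,3R)-3-(tert-butyldimethylsilyloxy)-3-methyl-1-[(2S,3R)-4-methylidene-5-oxo-2-(triethylsilyloxymethyl)oxolan-3-yl]-4-oxopentyl 2-methylprop-2-enoate (6S,7R,8R,10R) | C=C1C(=O)O[C@H](CO[Si](CC)(CC)CC)[C@H]1[C@H](OC(=O)C(C)=C)C[C@@](C)(O[Si](C)(C)C(C)(C)C)C(C)=O | intermediate
19 | alkoxydimethylsulfonium chloride at O5 of the methacrylate (not isolated) | C=C1C(=O)O[C@H](CO[S+](C)C)[C@H]1[C@H](OC(=O)C(C)=C)C[C@@](C)(O[Si](C)(C)C(C)(C)C)C(C)=O.[Cl-] | intermediate
20 | C5 aldehyde: 2-formyl analogue of 18 (6S,7R,8R,10R) | C=C1C(=O)O[C@H](C=O)[C@H]1[C@H](OC(=O)C(C)=C)C[C@@](C)(O[Si](C)(C)C(C)(C)C)C(C)=O | intermediate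
21 | C5 vinyl compound: 2-ethenyl analogue of 18 (6R,7R,8R,10R) | C=C1C(=O)O[C@H](C=C)[C@H]1[C@H](OC(=O)C(C)=C)C[C@@](C)(O[Si](C)(C)C(C)(C)C)C(C)=O | intermediate
22 | trans-fused 5-7 bis-lactone with (4Z)-enoate and (R)-2-(tert-butyldimethylsilyloxy)-2-methyl-3-oxobutyl chain on C8 (6R,7R,8R,10R) | C=C1C(=O)O[C@@H]2/C=C(/C)C(=O)O[C@H](C[C@@](C)(O[Si](C)(C)C(C)(C)C)C(C)=O)[C@@H]12 | intermediate
23 | lithium enolate (C1=C2) of 22 (not isolated) | C=C1C(=O)O[C@@H]2/C=C(/C)C(=O)O[C@H](C[C@@](C)(O[Si](C)(C)C(C)(C)C)C(=C)O[Li])[C@@H]12 | intermediate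
24 | O8-bridged bicyclo[4.4.1] lithium alkoxide at C3 (not isolated) | C=C1C(=O)O[C@@H]2/C=C(/C)[C@]3(O[Li])CC(=O)[C@](C)(O[Si](C)(C)C(C)(C)C)C[C@@H](O3)[C@@H]12 | intermediate
25 | dilithium salt of 26: delocalised 1,3-diketonate (drawn as C1 enolate) and C8 alkoxide (not isolated) | C=C1C(=O)O[C@@H]2/C=C(/C)C(=O)C=C(O[Li])[C@](C)(O[Si](C)(C)C(C)(C)C)C[C@@H](O[Li])[C@@H]12 | intermediate
26 | (4Z)-ten-membered 1,3-diketone (C1 and C3 ketones, 10-OTBS, free 8-OH, 6,12-α-methylene lactone; 6R,7R,8R,10R) | C=C1C(=O)O[C@@H]2/C=C(/C)C(=O)CC(=O)[C@](C)(O[Si](C)(C)C(C)(C)C)C[C@@H](O)[C@@H]12 | intermediate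
27 | desilylated 8,10-dihydroxy 1,3-diketone (not isolated) | C=C1C(=O)O[C@@H]2/C=C(/C)C(=O)CC(=O)[C@](C)(O)C[C@@H](O)[C@@H]12 | intermediate
28 | C3 hemiketal bridged through O10 (not isolated) | C=C1C(=O)O[C@@H]2/C=C(/C)[C@@]3(O)CC(=O)[C@@](C)(C[C@@H](O)[C@@H]12)O3 | intermediate
29 | 8-hydroxy furanoheliangolide (32 without the angeloyl group; 6R,7R,8R,10R) | C=C1C(=O)O[C@@H]2/C=C(/C)C3=CC(=O)[C@@](C)(C[C@@H](O)[C@@H]12)O3 | intermediate
30 | angelic acid, (Z)-2-methylbut-2-enoic acid | C/C=C(/C)C(=O)O | starting material
31 | angelic 2,4,6-trichlorobenzoic mixed anhydride (not isolated) | C/C=C(/C)C(=O)OC(=O)c1c(Cl)cc(Cl)cc1Cl | intermediate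
32 | 15-deoxybudlein A (6R,7R,8R,10R; 4Z; angelate Z) | C=C1C(=O)O[C@@H]2/C=C(/C)C3=CC(=O)[C@@](C)(C[C@@H](OC(=O)/C(C)=C\C)[C@@H]12)O3 | target

**Step count and risks**

Total step count: 16. Longest linear sequence: 13 steps (steps 1–5, then 9–16, from (S)-lactic acid).

Steps most likely to fail:

1. Step 14 (proposed new method). What may go wrong: the enolate may add reversibly without the bridged alkoxide collapsing toward the carbocycle, intermolecular condensation may outrun the transfer, or the freed C8 alkoxide may translactonise before the quench. Fallback with known reactions, leaving the route at 16 and rejoining it at 32: C2–C3 is made by an aldol addition and the ten-membered ring is closed at C4=C5 by metathesis. Mitsunobu esterification of 16 with angelic acid 30 (PPh3, DIAD) should give, with inversion at C8, the (8R)-angelate TES ether F1. Direct Swern oxidation then gives the angelate C5 aldehyde F2, and Takai methylenation gives the angelate C5 vinyl compound F3. The lithium enolate of the methyl ketone (LDA, THF, −78 °C) is added to methacrolein to give the isopropenyl carbinol aldol adduct F4 (either C3 epimer serves). Ring-closing metathesis of the isopropenyl and vinyl groups at high dilution (the trisubstituted angelate is inert) should give the ten-membered C3 carbinol F5; its C4=C5 geometry is not ring-enforced here and would have to be secured by separation. Aqueous HF in acetonitrile removes the TBS group to give the C3,C10-diol F6. Dess–Martin oxidation of the allylic C3 carbinol gives the α'-hydroxy-1,3-diketone angelate F7, which should cyclodehydrate on mildly acidic work-up to 32.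

2. Step 13. What may go wrong: the ruthenium alkylidene formed at the hindered allylic vinyl group may engage the electron-poor methacrylate too slowly, so that oligomerisation by cross-metathesis or catalyst decay outruns the seven-membered closure. Fallback, leaving the route at 16 and rejoining it at 22: the C4=C5 bond is made by an intramolecular Horner–Wadsworth–Emmons olefination instead. Mitsunobu esterification of 16 with 2-(diethoxyphosphoryl)propanoic acid gives, with inversion, the (8R)-phosphonopropionate F8. Direct Swern oxidation of the TES ether gives the phosphonate aldehyde F9. Masamune–Roush conditions (LiCl, iPr2NEt, MeCN, high dilution) then close the seven-membered enoate lactone, in which only the Z alkene fits, to give 22.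

3. Step 15. What may go wrong: loss of the tertiary silyl group may be slower than reactions of the free C8 hydroxyl, which can return the acyl group by attack on C3 (retro-Claisen) or ketalise C1 in competition with furanone closure. Fallback, leaving the route at 26 and rejoining it at 32: O8 is capped before O10 is unmasked. 26 is returned to its dilithium salt 25 (LiHMDS, THF, −78 °C) and the alkoxide oxygen is acylated with the mixed anhydride 31 to give the 8-O-angeloyl silyl diketone F10. Aqueous HF in acetonitrile then removes the TBS group and the furanone closes as in step 15, giving 32 directly.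

**Further compounds**

F1 | step 14 | (8R)-angelate TES ether (6S,7R,8R,10R) | C=C1C(=O)O[C@H](CO[Si](CC)(CC)CC)[C@H]1[C@H](OC(=O)/C(C)=C\C)C[C@@](C)(O[Si](C)(C)C(C)(C)C)C(C)=O
F2 | step 14 | angelate C5 aldehyde | C=C1C(=O)O[C@H](C=O)[C@H]1[C@H](OC(=O)/C(C)=C\C)C[C@@](C)(O[Si](C)(C)C(C)(C)C)C(C)=O
F3 | step 14 | angelate C5 vinyl compound | C=C1C(=O)O[C@H](C=C)[C@H]1[C@H](OC(=O)/C(C)=C\C)C[C@@](C)(O[Si](C)(C)C(C)(C)C)C(C)=O
F4 | step 14 | isopropenyl carbinol aldol adduct (C3 epimers) | C=C1C(=O)O[C@H](C=C)[C@H]1[C@H](OC(=O)/C(C)=C\C)C[C@@](C)(O[Si](C)(C)C(C)(C)C)C(=O)CC(O)C(C)=C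
F5 | step 14 | ten-membered C3 carbinol (4Z; C3 epimers) | C=C1C(=O)O[C@@H]2/C=C(/C)C(O)CC(=O)[C@](C)(O[Si](C)(C)C(C)(C)C)C[C@@H](OC(=O)/C(C)=C\C)[C@@H]12
F6 | step 14 | C3,C10-diol (C3 epimers) | C=C1C(=O)O[C@@H]2/C=C(/C)C(O)CC(=O)[C@](C)(O)C[C@@H](OC(=O)/C(C)=C\C)[C@@H]12
F7 | step 14 | α'-hydroxy-1,3-diketone angelate | C=C1C(=O)O[C@@H]2/C=C(/C)C(=O)CC(=O)[C@](C)(O)C[C@@H](OC(=O)/C(C)=C\C)[C@@H]12
F8 | step 13 | (8R)-phosphonopropionate (phosphonate α-carbon unassigned) | C=C1C(=O)O[C@H](CO[Si](CC)(CC)CC)[C@H]1[C@H](OC(=O)C(C)P(=O)(OCC)OCC)C[C@@](C)(O[Si](C)(C)C(C)(C)C)C(C)=O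
F9 | step 13 | phosphonate aldehyde | C=C1C(=O)O[C@H](C=O)[C@H]1[C@H](OC(=O)C(C)P(=O)(OCC)OCC)C[C@@](C)(O[Si](C)(C)C(C)(C)C)C(C)=O
F10 | step 15 | 8-O-angeloyl silyl diketone | C=C1C(=O)O[C@@H]2/C=C(/C)C(=O)CC(=O)[C@](C)(O[Si](C)(C)C(C)(C)C)C[C@@H](OC(=O)/C(C)=C\C)[C@@H]12
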